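3 questions are put to these flasks, and the readings are of product, c(product), over time.

| flask | starting material | partner | free catalyst | time |
|---|---|---|---|---|
| alpha | 0.400 M | 1.00 M | 8.00 × 10⁻⁴ M |  |
| epsilon | 0.800 M | 1.00 M | 8.00 × 10⁻⁴ M |  |
| delta | 0.400 M | 3.00 M | 8.00 × 10⁻⁴ M |  |
| theta | 0.400 M | 1.00 M | 4.00 × 10⁻⁴ M |  |
| gamma | 0.120 M | 0.720 M | 8.00 × 10⁻⁴ M | 4.0 h |

| run | time / h | [product] / M |
|---|---|---|
| alpha run | 0.57 | 0.1152 |
| alpha run | 1.1 | 0.1782 |
| alpha run | 1.7 | 0.2183 |
| alpha run | 2.3 | 0.2434 |
| alpha run | 2.9 | 0.2551 |
| alpha run | 3.4 | 0.2615 |
| alpha run | 4.0 | 0.2674 |
| epsilon run | 0.57 | 0.2324 |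
| epsilon run | 1.1 | 0.3539 |
| epsilon run | 1.7 | 0.4309 |
| epsilon run | 2.3 | 0.4749 |
| epsilon run | 2.9 | 0.5011 |
| epsilon run | 3.4 | 0.5116 |
| epsilon run | 4.0 | 0.5201 |
| delta run | 0.57 | 0.1198 |
| delta run | 1.1 | 0.1835 |
| delta run | 1.7 | 0.2261 |
| delta run | 2.3 | 0.2504 |
| delta run | 2.9 | 0.2612 |
| delta run | 3.4 | 0.2681 |
| delta run | 4.0 | 0.2728 |
| theta run | 0.57 | 0.0626 |
| theta run | 1.1 | 0.1043 |
| theta run | 1.7 | 0.1379 |
| theta run | 2.3 | 0.1609 |
| theta run | 2.9 | 0.1736 |
| theta run | 3.4 | 0.1819 |
| theta run | 4.0 | 0.1909 |

(each reading ± 0.001 M)

- order of the initial rate in [partner], near the charge of the alpha run, the rate being that where two percent of its starting material are product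
- order of the initial rate in [starting material], near the charge of the alpha run, the rate being that where two percent of its starting material are product (one fixed amount of product, the same in the runs compared)
- product in the gamma run at 4.0 h, as a share of the starting material charged

- Overall: starting material + partner -> product, with free catalyst as catalyst.
- Constant volume, constant temperature.
- A reading of a species includes what of it is bound.
- An order is taken over about fifteen percent of the charge, up and down.

**What do the curves show?** In the alpha run, c(product) reaches 66.8 % of the charge at 4.0 h. In the delta run, with partner at 3.00 M, it reaches 68.2 %.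

**What do you make of that?** My own reading is that starting material leaves by two pseudo-first-order channels: a catalysed one giving product, and a leak giving none.

**Your numbers?** In the alpha run, the mean rates from the first to third reading and from the third to fifth give a total constant of 0.936 h⁻¹. Dividing the last reading by the part of that decay completed gives the catalysed share, the fraction of lost starting material that becomes product: 0.685. As times, the catalysed channel takes 1.56 h and the leak 3.39 h, so the leak is slower.

**That is one run. Test it.** Take the theta run, with catalyst at half the alpha charge. If the catalysed time scales inversely with catalyst, it becomes 3.12 h, while the leak time stays. Then 0.615 h⁻¹ is the total constant, and the share at 4.0 h comes to 47.7 %. The theta reading is 47.7 %.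

**The orders?** The first delta reading over the first alpha reading is 1.04, a mean order in partner of 0.0356 between those charges, a reading with its scatter. The first epsilon reading over the first alpha reading gives an order in starting material of 1.01.

**And the gamma run?** Both channels are taken as first order in starting material, so its charge drops out. Partner at 0.720 M stretches the catalysed time to 1.58 h. With 0.928 h⁻¹, I expect 66.6 % at 4.0 h.

**The forecast?** It gives an order in partner of 0.05, an order in starting material of 1 and a gamma share of 68 %, on this ground: “It looks like first-order consumption of starting material with the catalyst dying”. Its partner order is higher than mine, and its gamma share is higher too.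

**The result.** The simulation gives an order in partner of 0.039, an order in starting material of 1.0 and a gamma share of 66.9 %.

    free catalyst + partner ⇌ catalyst-reagent complex, settled at all times (25.40 M⁻¹)
    catalyst-reagent complex + starting material → product + free catalyst (860.4 M⁻¹ h⁻¹)
    free catalyst + product → spent catalyst + product (4.536 M⁻¹ h⁻¹)
    starting material → decomposed substrate (0.2956 h⁻¹)

The conversion of free catalyst into spent catalyst moves the readings by 6.3 scatter units, root mean square, yet it makes no difference to the gamma share. The carried share gave 66.6 % for the gamma run. In the epsilon run, with twice the alpha charge of starting material, the same catalysed share and total constant put a quarter of the charge at 0.485 h, and the epsilon run reaches it at 0.473 h.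

All runs are calculated for an exercise; noise was put on by code.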